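Ring A of the target (C1–C5, C10; eudesmane numbering) is taken intact from (S)-carvone: its isopropenyl-bearing carbon is C1, its α′ carbon C10 and its carbonyl carbon C5. Everything rests on disconnecting ring B at C9–C10 and C5=C6. The key step, a Robinson annulation of the α′ enolate of trans-6-methylcarvone with methyl vinyl ketone, forms both bonds, closes ring B and sets quaternary C10 in one operation; it exploits the C1 stereocentre beside C10, which sends the butanone chain to the face opposite the isopropenyl group. The precursor is carvone carrying one extra α′ methyl group. The isopropenyl group is later cut down to the C1 aldehyde and joined to the acyl trione by reductive Knoevenagel alkylation.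

Key step: step 2

Remarks on the chemistry:
- The decalin is numbered as a eudesmane: ring A = C1–C5 and C10, ring B = C5–C10, methyls on C4 and C10, C1′ = the carbon attached to C1. "Syn" and "anti" refer to the C10 methyl group.
- The target is (1R,4S,5S,7S,10R) in this numbering: the C1 arm and the C7 isopropenyl are syn to the C10 methyl, and H5 and the 4-OH are anti (trans-decalin).
- The trione unit is written as the enol tautomer of the target SMILES.
- The minor cis epimer from step 1 is not removed, because that centre is planarised again in step 2.

Step 1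
Reactants: 1 (S)-(+)-carvone; 2 iodomethane
Product: 3 trans-6-methylcarvone
Conditions: LDA, THF, −78 °C; MeI, −78 → 0 °C
Reagents that add atoms: none
Why: Kinetic deprotonation of the enone with LDA takes place at the α′ CH2 (cross-conjugated enolate) and the enolate alkylation with iodomethane occurs mainly anti to the neighbouring isopropenyl group, which should give the trans isomer.

Step 2
Reactants: 3 trans-6-methylcarvone; 4 methyl vinyl ketone
Product: 6 linear dienone (3,5-dien-7-one with the C10 methyl syn to the C1 isopropenyl), via Michael adduct 5 (not isolated)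
Conditions: LDA, THF, −78 → −20 °C, recool; MVK (slow addition), −78 °C; AcOH, −78 °C; concentrate; then KOH, MeOH, rt → 50 °C
Reagents that add atoms: none
Why: LDA removes the single α′ hydrogen of 3 to give the cross-conjugated lithium enolate, which adds through C10 to methyl vinyl ketone in a Michael reaction (C9–C10 bond, quaternary C10); after the cold acetic acid quench, KOH in methanol forms the methyl enolate of the side-chain ketone, which attacks the enone carbonyl C5, and the aldol loses water to the linear dienone (C5=C6 bond). The closest known reaction type is the Robinson annulation of a kinetically generated α′ enolate of a carvone derivative. Ring B closes by intramolecular aldol condensation, a 6-(enolendo)-exo-trig closure. The new stereocentre C10 is controlled by the adjacent carvone-derived centre C1: the vinyl ketone approaches the enolate face opposite the isopropenyl group, so the C10 methyl should end cis to it. The step needs α′ and not γ deprotonation, which kinetic deprotonation with LDA at low temperature secures, and it needs aldol closure at C5 and not a second Michael addition of the chain enolate to C3, which is secured by protonating the adduct cold and by the irreversible dehydration under protic base, where the competing Michael closure is reversible.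

Step 3
Reactants: 6 linear dienone
Product: 7 β,γ-enone (C4=C5 alkene, C7 ketone, C1 isopropenyl)
Conditions: Li, NH3(l)/THF, t-BuOH (1 equiv), −78 °C; solid NH4Cl
Reagents that add atoms: none
Why: Dissolving-metal (Birch-type) 1,6-reduction puts two electrons and a proton at C3 to give the C4=C5–C6=C7 dienolate, whose kinetic protonation at the α carbon C6 by solid ammonium chloride should deliver the deconjugated enone, the isolated isopropenyl group being inert to lithium in ammonia and no stereocentre being formed.

Step 4
Reactants: 7 β,γ-enone
Product: 9 4-hydroxy-5-en-7-one carrying the C1 isopropenyl group (4-OH anti), via epoxy ketone 8 (not isolated)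
Conditions: mCPBA (1.0 equiv), CH2Cl2/aq. NaHCO3, 0 °C; then DBU, CH2Cl2, rt
Reagents that add atoms: mCPBA (3-chloroperoxybenzoic acid), OOC(=O)c1cccc(Cl)c1
Why: Prilezhaev epoxidation should select the electron-rich tetrasubstituted C4=C5 alkene over the 1,1-disubstituted isopropenyl group and occur on the face anti to the axial C10 methyl, and DBU then opens the β,γ-epoxy ketone by E1cB elimination through the C6 enolate, so the C4 carbinol oxygen is fixed anti to the C10 methyl.

Step 5
Reactants: 9 4-hydroxy-5-en-7-one carrying the C1 isopropenyl group
Product: 11 1-acetyl-4-hydroxy-5-en-7-one, via ozonide 10 (not isolated)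
Conditions: O3, CH2Cl2, −78 °C (Sudan III end point); Me2S, −78 °C → rt
Reagents that add atoms: ozone, [O-][O+]=O
Why: Ozonolysis is chemoselective for the electron-rich isopropenyl group over the electron-poor conjugated C5=C6 alkene, and reductive cleavage of the ozonide should leave the C1 acetyl group with C1 untouched.

Step 6
Reactants: 11 1-acetyl-4-hydroxy-5-en-7-one
Product: 12 1-acetyl-4-hydroxy-trans-decalin-7-one (H5 anti)
Conditions: H2 (1 atm), [Ir(cod)(PCy3)(py)]PF6 (5 mol %), CH2Cl2, rt
Reagents that add atoms: none
Why: Hydroxyl-directed homogeneous hydrogenation with Crabtree's catalyst: the tertiary allylic C4 hydroxyl binds iridium and both hydrogens should be delivered to C5=C6 from its own face, which is also the face free of the angular methyl, so H5 ends anti to the C10 methyl (trans ring fusion).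

Step 7
Reactants: 12 1-acetyl-4-hydroxy-trans-decalin-7-one
Product: 13 C7 ethylene acetal of 12
Conditions: HOCH2CH2OH, PPTS (cat.), benzene, reflux (Dean–Stark)
Reagents that add atoms: ethylene glycol, OCCO
Why: Acid-catalysed acetalisation (dioxolane formation) should be selective for the unhindered ring ketone C7 because the acetyl carbonyl sits on C1 next to quaternary C10, the same discrimination that separates 3- from 20-ketones in pregnanes, and PPTS is too weak to dehydrate the tertiary alcohol.

Step 8
Reactants: 13 C7 ethylene acetal of 12
Product: 14 C1 carboxylic acid (acetal retained)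
Conditions: Br2, NaOH, H2O/1,4-dioxane, 0 → 10 °C, dark; then cold 1 M HCl to pH 4
Reagents that add atoms: sodium hydroxide, [Na+].[OH-]
Why: Haloform reaction: exhaustive bromination of the acetyl CH3 and hydroxide-induced C–C cleavage should give the acid one carbon shorter, the acetal and the tertiary alcohol being stable to base and the equatorial C1 configuration being the thermodynamic one.

Step 9
Reactants: 14 C1 carboxylic acid
Product: 16 1-(hydroxymethyl)-4-hydroxy-trans-decalin-7-one, via hydroxymethyl acetal 15 (not isolated)
Conditions: LiAlH4, THF, 0 °C → reflux; then 1 M HCl, THF, rt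
Reagents that add atoms: water, O
Why: Lithium aluminium hydride reduction of the carboxylic acid gives the primary alcohol while the dioxolane is inert, and dilute aqueous acid then hydrolyses the acetal without touching the tertiary alcohol.

Step 10
Reactants: 16 1-(hydroxymethyl)-4-hydroxy-trans-decalin-7-one
Product: 17 7-carbonitrile (C7 epimer mixture)
Conditions: TosMIC, t-BuOK, DME, EtOH (2 equiv), 0 → 35 °C
Reagents that add atoms: TosMIC (4-toluenesulfonylmethyl isocyanide), Cc1ccc(cc1)S(=O)(=O)C[N+]#[C-]
Why: Van Leusen reductive cyanation should convert the unhindered ketone into the nitrile with one added carbon (addition, oxazoline formation, loss of sulfinate and deformylation), the hydroxyls being tolerated as alkoxides and the C7 mixture being corrected in step 11.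

Step 11
Reactants: 17 7-carbonitrile
Product: 20 equatorial 7-acetyl compound (acetyl syn), via ketimine 18 (not isolated), via axial acetyl epimer 19 (not isolated)
Conditions: MeLi (5 equiv), Et2O, 0 °C → rt; 1 M HCl, 0 °C; then NaOMe (cat.), MeOH, rt
Reagents that add atoms: methyllithium, [Li]C; water, O
Why: Organolithium addition to the nitrile stops at the N-lithio ketimine (the two alkoxides are spectators), acid hydrolysis frees the methyl ketone, and methoxide equilibration through the enolate should place the acetyl group equatorial at C7, that is syn to the C10 methyl.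

Step 12
Reactants: 20 equatorial 7-acetyl compound
Product: 21 7-isopropenyl-1-(hydroxymethyl)decalin-4-ol
Conditions: Ph3PCH3Br, t-BuOK (excess), THF, 0 → 50 °C
Reagents that add atoms: methyltriphenylphosphonium bromide, C[P+](c1ccccc1)(c1ccccc1)c1ccccc1.[Br-]
Why: Wittig methylenation of the methyl ketone with excess ylide (which also covers the two hydroxyls) should give the isopropenyl group, and any enolisation only returns the favoured equatorial C7 epimer.

Step 13
Reactants: 21 7-isopropenyl-1-(hydroxymethyl)decalin-4-ol
Product: 22 C1 aldehyde
Conditions: TEMPO (cat.), PhI(OAc)2, CH2Cl2, rt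
Reagents that add atoms: none
Why: Oxoammonium (TEMPO) oxidation is selective for the primary alcohol, stops at the aldehyde, leaves the tertiary alcohol and the alkene alone and is not basic enough to epimerise C1.

Step 14
Reactants: 23 phloroglucinol; 24 isovaleryl chloride
Product: 25 isovalerylphloroglucinol
Conditions: AlCl3, PhNO2, rt → 60 °C; aq. HCl work-up
Reagents that add atoms: none
Why: Friedel–Crafts C-acylation of the electron-rich arene, where the first acyl group deactivates the ring and should stop the reaction at the mono-ketone.

Step 15
Reactants: 25 isovalerylphloroglucinol; 2 iodomethane (2 equiv)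
Product: 26 acyl trione (gem-dimethyl, enol form)
Conditions: NaOMe (3 equiv), MeI (2.2 equiv), MeOH, 0 °C → rt
Reagents that add atoms: iodomethane (second equivalent), CI
Why: Dearomative double C-methylation of the acylphloroglucinol phenolate consumes two equivalents of iodomethane: the first methyl enters at a free ring carbon and the second should enter at that same, now more electron-rich carbon to give the gem-dimethyl enolised trione, the stoichiometry limiting over-methylation.

Step 16
Reactants: 22 C1 aldehyde; 26 acyl trione
Product: 28 target, via alkylidene trione 27 (not isolated)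
Conditions: Hantzsch ester, L-proline (20 mol %), CH2Cl2, rt
Reagents that add atoms: none
Why: Organocatalytic reductive alkylation: Knoevenagel condensation of the aldehyde with the only free nucleophilic ring carbon of the trione gives the alkylidene trione, which the Hantzsch ester should reduce by conjugate hydride transfer, no stereocentre being formed and C1 staying in its favoured equatorial configuration.

Compound list
1 | (S)-(+)-carvone, (5S)-2-methyl-5-(prop-1-en-2-yl)cyclohex-2-en-1-one | CC1=CC[C@H](C(C)=C)CC1=O | starting material
2 | iodomethane | CI | starting material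
3 | trans-6-methylcarvone, (5S,6R)-2,6-dimethyl-5-(prop-1-en-2-yl)cyclohex-2-en-1-one | CC1=CC[C@H](C(C)=C)[C@@H](C)C1=O | intermediate
4 | methyl vinyl ketone (but-3-en-2-one) | CC(=O)C=C | starting material
5 | Michael adduct, 2,6-dimethyl-6-(3-oxobutyl)-5-(prop-1-en-2-yl)cyclohex-2-en-1-one with the oxobutyl chain trans to the isopropenyl group (not isolated) | CC1=CC[C@H](C(C)=C)[C@@](C)(CCC(C)=O)C1=O | intermediate
6 | linear dienone, (4aR,5R)-4a,8-dimethyl-5-(prop-1-en-2-yl)-4,4a,5,6-tetrahydronaphthalen-2(3H)-one (C3=C4 and C5=C6 alkenes, C7 ketone, C10 methyl syn to C1 isopropenyl) | CC1=CC[C@H](C(C)=C)[C@@]2(C)CCC(=O)C=C12 | intermediate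
7 | β,γ-enone: C4=C5 alkene, C7 ketone, C1 isopropenyl syn | O=C1CC[C@]2(C)[C@@H](C(C)=C)CCC(C)=C2C1 | intermediate
8 | 4,5-epoxy-7-ketone, epoxide oxygen anti (not isolated) | O=C1CC[C@]2(C)[C@@H](C(C)=C)CC[C@]3(C)O[C@]23C1 | intermediate
9 | 4-hydroxy-5-en-7-one with C1 isopropenyl syn and 4-OH anti | O=C1CC[C@]2(C)[C@@H](C(C)=C)CC[C@](C)(O)C2=C1 | intermediate
10 | ozonide (3-methyl-1,2,4-trioxolan-3-yl at C1) of 9, trioxolane carbon undefined (not isolated) | O=C1CC[C@]2(C)[C@@H](C3(C)OCOO3)CC[C@](C)(O)C2=C1 | intermediate
11 | 1-acetyl-4-hydroxy-5-en-7-one (acetyl syn, 4-OH anti) | O=C1CC[C@]2(C)[C@@H](C(C)=O)CC[C@](C)(O)C2=C1 | intermediate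
12 | 1-acetyl-4-hydroxy-trans-decalin-7-one (H5 anti) | O=C1CC[C@]2(C)[C@@H](C(C)=O)CC[C@](C)(O)[C@H]2C1 | intermediate
13 | C7 ethylene acetal (dioxolane) of 12 | C12(OCCO1)CC[C@]3(C)[C@@H](C(C)=O)CC[C@](C)(O)[C@H]3C2 | intermediate
14 | C1 carboxylic acid, C7 dioxolane, 4-OH | C12(OCCO1)CC[C@]3(C)[C@@H](C(=O)O)CC[C@](C)(O)[C@H]3C2 | intermediate
15 | C1 hydroxymethyl, C7 dioxolane, 4-OH (not isolated) | C12(OCCO1)CC[C@]3(C)[C@@H](CO)CC[C@](C)(O)[C@H]3C2 | intermediate
16 | 1-(hydroxymethyl)-4-hydroxy-trans-decalin-7-one | O=C1CC[C@]2(C)[C@@H](CO)CC[C@](C)(O)[C@H]2C1 | intermediate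
17 | 7-carbonitrile of the 1-(hydroxymethyl)-4-hydroxy-trans-decalin (C7 epimer mixture, C7 left undefined) | N#CC1CC[C@]2(C)[C@@H](CO)CC[C@](C)(O)[C@H]2C1 | intermediate
18 | C7 methyl ketimine (C7 undefined, not isolated) | CC(=N)C1CC[C@]2(C)[C@@H](CO)CC[C@](C)(O)[C@H]2C1 | intermediate
19 | axial 7-acetyl epimer (acetyl anti, not isolated) | CC(=O)[C@@H]1CC[C@]2(C)[C@@H](CO)CC[C@](C)(O)[C@H]2C1 | intermediate
20 | equatorial 7-acetyl-1-(hydroxymethyl)-trans-decalin-4-ol (acetyl syn) | CC(=O)[C@H]1CC[C@]2(C)[C@@H](CO)CC[C@](C)(O)[C@H]2C1 | intermediate
21 | 7-isopropenyl-1-(hydroxymethyl)-4,10-dimethyl-trans-decalin-4-ol | C=C(C)[C@H]1CC[C@]2(C)[C@@H](CO)CC[C@](C)(O)[C@H]2C1 | intermediate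
22 | C1 aldehyde, 4-hydroxy-7-isopropenyl-4,10-dimethyl-trans-decalin-1-carbaldehyde | C=C(C)[C@H]1CC[C@]2(C)[C@@H](C=O)CC[C@](C)(O)[C@H]2C1 | intermediate
23 | phloroglucinol (benzene-1,3,5-triol) | Oc1cc(O)cc(O)c1 | starting material
24 | isovaleryl chloride (3-methylbutanoyl chloride) | CC(C)CC(Cl)=O | starting material
25 | isovalerylphloroglucinol, 3-methyl-1-(2,4,6-trihydroxyphenyl)butan-1-one | CC(C)CC(=O)c1c(O)cc(O)cc1O | intermediate
26 | acyl trione, 3,5-dihydroxy-6,6-dimethyl-2-(3-methylbutanoyl)cyclohexa-2,4-dien-1-one | CC(C)CC(=O)C1=C(O)C=C(O)C(C)(C)C1=O | intermediate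
27 | alkylidene trione (Knoevenagel adduct, C1′=C ring, geometry undefined, not isolated) | C=C(C)[C@H]1CC[C@]2(C)[C@@H](C=C3C(=O)C(C)(C)C(=O)C(C(=O)CC(C)C)=C3O)CC[C@](C)(O)[C@H]2C1 | intermediate
28 | 3,5-dihydroxy-4-{[(1R,4S,4aS,6S,8aR)-4-hydroxy-4,8a-dimethyl-6-(prop-1-en-2-yl)decahydronaphthalen-1-yl]methyl}-6,6-dimethyl-2-(3-methylbutanoyl)cyclohexa-2,4-dien-1-one (CNP0490948.1) | C=C(C)[C@H]1CC[C@]2(C)[C@@H](CC3=C(O)C(C)(C)C(=O)C(C(=O)CC(C)C)=C3O)CC[C@](C)(O)[C@H]2C1 | target

Total step count: 16.
Longest linear sequence: 14 steps (steps 1–13 and 16); the trione branch (steps 14–15) is two steps.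

Steps most likely to fail

Step 2 (key step). The lithium enolate may polymerise methyl vinyl ketone, proton transfer between enolate and adduct may erode the conversion, or the chain enolate may add a second time, intramolecularly, to C3 before it is protonated. The fallback sets out from 3. Its lithium enolate is added to the α-silyl vinyl ketone 3-(trimethylsilyl)but-3-en-2-one, whose adduct enolate is silicon-stabilised and should neither polymerise nor cyclise. This should give the α-silyl 1,5-diketone F1. KOH in methanol then removes silicon and performs the aldol condensation, and the route is rejoined at 6.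

Step 16. Condensation at the hindered, α-branched aldehyde may be slow, and the alkylidene trione may be diverted into dimers or bis-adducts before hydride transfer. The fallback sets out from 22 and 26. Condensing them in the presence of thiophenol (piperidinium acetate, EtOH) should trap the alkylidene trione as the isolable phenylthio adduct F2. Radical desulfurisation (Bu3SnH, AIBN, toluene, 80 °C) should then cleave the activated C–S bond and arrive at 28.

Step 3. The dienolate may be protonated under thermodynamic instead of kinetic control, or the β,γ-alkene may slip into conjugation during quench and work-up, which would remove the alkene that step 4 needs.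

Further compounds
F1 | step 2 | 2,6-dimethyl-6-[3-oxo-2-(trimethylsilyl)butyl]-5-(prop-1-en-2-yl)cyclohex-2-en-1-one, chain trans to isopropenyl, silyl-bearing carbon undefined | CC1=CC[C@H](C(C)=C)[C@@](C)(CC([Si](C)(C)C)C(C)=O)C1=O
F2 | step 16 | C1′-phenylthio adduct of the target skeleton (C1′ undefined) | C=C(C)[C@H]1CC[C@]2(C)[C@@H](C(Sc3ccccc3)C3=C(O)C(C)(C)C(=O)C(C(=O)CC(C)C)=C3O)CC[C@](C)(O)[C@H]2C1
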